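**Retrosynthetic overview**
1. The target is two fully substituted phloroglucinol rings joined by one CH2. The last operations are Friedel-Crafts acetylation of the single aromatic CH of ring A, then chelation-controlled cleavage of the two methyl ethers that flank the new acetyl group.
2. The strategy rests on ring B (B1 CH2 bridge, B2 OH, B3 isopentyl, B4 OH, B5 isobutyryl, B6 OH). Cutting B1-B2 and B4-B5 divides it into B1-B6-B5 plus the isobutyryl carbonyl (a beta-diketone, used as its 1,3-bis(silyloxy)diene) and B2-B3-B4 (isopentylmalonyl dichloride).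
3. The diketone comes from 2,4,6-trimethoxy-3-methylbenzaldehyde and 5-methylhexane-2,4-dione by boron-templated aldol condensation and hydrogenation; the aldehyde comes from symmetrical 2,4,6-trimethoxytoluene.
4. Ring A is bought as an arene; ring B is the only ring formed, in one flask from acyclic parts.

Key step: step 8

Assumption: compound 6 is drawn as one of two O-silyl positional isomers that interconvert by 1,5-silyl shift and both lead to diene 7; the Z enol ether geometries drawn for 6, 7 and 11 and the diastereomeric composition of 11 and 13 are of no consequence, because all of these elements vanish when ring B aromatises.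

**Step 1**
Reactants: 1 2,4,6-trimethoxytoluene
Product: 2 2,4,6-trimethoxy-3-methylbenzaldehyde
Conditions: POCl3 (1.2 equiv), DMF, 0 °C to 60 °C; then ice water
Reagents that add atoms: N,N-dimethylformamide, CN(C)C=O; water, O
Why: Vilsmeier-Haack formylation; the two free ring positions of 1 are equivalent by symmetry and each is ortho/para to three methoxy groups, so a single aldehyde should form.

**Step 2**
Reactants: 2 2,4,6-trimethoxy-3-methylbenzaldehyde; 3 5-methylhexane-2,4-dione
Product: 4 (E)-6-methyl-1-(2,4,6-trimethoxy-3-methylphenyl)hept-1-ene-3,5-dione (largely enolised)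
Conditions: 3 (1.2 equiv), B2O3 (0.7 equiv), EtOAc, 75 °C; then 2, B(OBu)3 (2 equiv); n-BuNH2 (0.3 equiv, slow addition), 75 °C; then 0.4 M aq. HCl, 60 °C
Reagents that add atoms: none
Why: Boron-templated aldol condensation of the Pabon type used for curcuminoids; chelation of the diketone to boron blocks Knoevenagel reaction at the central CH2, the methyl terminus is the only end that can condense and dehydrate (the isopropyl methine cannot give an enone), and the conjugated E alkene should result.

**Step 3**
Reactants: 4 (E)-6-methyl-1-(2,4,6-trimethoxy-3-methylphenyl)hept-1-ene-3,5-dione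
Product: 5 6-methyl-1-(2,4,6-trimethoxy-3-methylphenyl)heptane-3,5-dione
Conditions: H2 (1 atm), 10% Pd/C, EtOAc, rt, stopped after one equivalent of H2
Reagents that add atoms: none
Why: Heterogeneous catalytic hydrogenation of the styryl C=C, as in the reduction of curcuminoids to their tetrahydro derivatives; the enolised diketone and the aryl ethers are not reduced under these conditions.

**Step 4**
Reactants: 5 6-methyl-1-(2,4,6-trimethoxy-3-methylphenyl)heptane-3,5-dione
Product: 6 (Z)-6-methyl-5-(trimethylsilyloxy)-1-(2,4,6-trimethoxy-3-methylphenyl)hept-4-en-3-one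
Conditions: TMSCl (1.5 equiv), Et3N (1.6 equiv), toluene, rt, 48 h; filtration under Ar, concentration
Reagents that add atoms: chlorotrimethylsilane, C[Si](C)(C)Cl
Why: O-silylation of the chelated cis-enol of the 1,3-diketone (silyl enol ether formation), the first stage of the standard two-stage preparation of 1,3-bis(silyloxy)-1,3-dienes.

**Step 5**
Reactants: 6 (Z)-6-methyl-5-(trimethylsilyloxy)-1-(2,4,6-trimethoxy-3-methylphenyl)hept-4-en-3-one
Product: 7 (2Z,4Z)-6-methyl-3,5-bis(trimethylsilyloxy)-1-(2,4,6-trimethoxy-3-methylphenyl)hepta-2,4-diene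
Conditions: LiN(iPr)2 (LDA, 1.3 equiv), THF, −78 °C, 1 h; TMSCl (1.5 equiv), −78 °C to rt; pentane, filtration under Ar; used crude
Reagents that add atoms: chlorotrimethylsilane, C[Si](C)(C)Cl
Why: Kinetic deprotonation and O-silylation of the beta-silyloxy enone; the chain methylene next to the benzylic CH2 is the favoured site in either silyl isomer (alpha-prime to the carbonyl in the isomer drawn, gamma-vinylogous in the other), the only alternative being the hindered isopropyl methine, and at −78 °C the amide base should not metalate the aryl CH.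

**Step 6**
Reactants: 8 diethyl 2-(3-methylbutyl)propanedioate
Product: 9 2-(3-methylbutyl)propanedioic acid
Conditions: KOH (3 equiv), EtOH/H2O, reflux; then aq. HCl to pH 1 at 0 °C, extraction without heating
Reagents that add atoms: potassium hydroxide, [K+].[OH-]
Why: Saponification of the malonic diester; acidification and isolation in the cold avoid decarboxylation of the malonic acid.

**Step 7**
Reactants: 9 2-(3-methylbutyl)propanedioic acid
Product: 10 2-(3-methylbutyl)propanedioyl dichloride
Conditions: SOCl2 (neat, excess), 50 °C; distillation under reduced pressure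
Reagents that add atoms: thionyl chloride, O=S(Cl)Cl
Why: Conversion of the diacid into the diacid chloride with thionyl chloride, standard for alkylmalonic acids; no base is present, so dehydrochlorination to a chlorocarbonyl ketene is held back.

**Step 8**
Reactants: 7 (2Z,4Z)-6-methyl-3,5-bis(trimethylsilyloxy)-1-(2,4,6-trimethoxy-3-methylphenyl)hepta-2,4-diene; 10 2-(3-methylbutyl)propanedioyl dichloride
Product: 14 2-methyl-1-[2,4,6-trihydroxy-3-(3-methylbutyl)-5-[(2,4,6-trimethoxy-3-methylphenyl)methyl]phenyl]propan-1-one, via triketo acid chloride 11 (not isolated), via 4-hydroxy-2-pyrone 12 (not isolated), via triketo methyl ester 13 (not isolated)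
Conditions: 7 added slowly to 10 (1.1 equiv), CH2Cl2 (0.05 M), −78 °C to rt, no Lewis acid; volatiles removed; Mg(OMe)2 (4 equiv), MeOH, reflux, Ar; then aq. HCl
Reagents that add atoms: none
Why: Proposed new method: the terminal diene carbon B1, the most nucleophilic site of a 1,3-bis(silyloxy)diene, should attack one COCl of 10 without Lewis acid in a vinylogous Mukaiyama-type C-acylation (known for simple acid chlorides, not yet shown for a malonyl dichloride on a diketone-derived diene), which forms B1-B2 and gives 11 with loss of TMSCl. The second COCl is then captured in a six-membered closure, by carbon B5 of the remaining silyloxy enone to give 14 directly or, more probably under neutral conditions, by the enol oxygen on B6 to give pyrone 12. Methanolic Mg(OMe)2 opens 12 to the magnesium chelate of ester 13, whose 1,3-diketonate carbon B5 adds to the ester carbonyl B4 in a Claisen (Dieckmann-type) condensation that forms B4-B5 and closes ring B as a 6-exo-trig process, allowed in both its enolendo and enolexo description, after which the trione tautomerises irreversibly to the arene; the closest known reactions are [3+3] cyclisations of 1,3-bis(silyloxy)dienes with 1,3-dielectrophiles and the Mg(OMe)2-mediated conversion of 6-(2-oxoalkyl)-4-hydroxy-2-pyrones into acylphloroglucinols. No stereocentre is present in 14, and those of 11 and 13 are lost on aromatisation. The step needs terminal before central attack, which the vinylogous reactivity of the diene and the absence of a Lewis acid secure (the free CH of ring A is then also left alone), and Claisen rather than aldol closure, which the isopentyl group secures because the only other six-membered closure, B3 onto the isobutyryl carbonyl, would give a quaternary carbon that cannot aromatise and reverts. Because the two COCl groups of 10 are equivalent and all three carbon substituents are in place before the ring becomes electron-rich, only one constitution can result.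

**Step 9**
Reactants: 14 2-methyl-1-[2,4,6-trihydroxy-3-(3-methylbutyl)-5-[(2,4,6-trimethoxy-3-methylphenyl)methyl]phenyl]propan-1-one
Product: 15 1-[3-[(3-acetyl-2,4,6-trimethoxy-5-methylphenyl)methyl]-2,4,6-trihydroxy-5-(3-methylbutyl)phenyl]-2-methylpropan-1-one
Conditions: AlCl3 (5 equiv), CH2Cl2/MeNO2, 0 °C, 15 min; then AcCl (1.3 equiv), 0 °C; ice/aq. HCl
Reagents that add atoms: acetyl chloride, CC(=O)Cl
Why: Friedel-Crafts acylation at the only aromatic CH of the molecule, which is ortho to two and para to one methoxy group; ring B has no free carbon, its phenols are first tied up as aluminium phenolates so that O-acylation is disfavoured, and the low temperature should hold back ether cleavage.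

**Step 10**
Reactants: 15 1-[3-[(3-acetyl-2,4,6-trimethoxy-5-methylphenyl)methyl]-2,4,6-trihydroxy-5-(3-methylbutyl)phenyl]-2-methylpropan-1-one
Product: 16 1-[3-[(3-acetyl-2,4-dihydroxy-6-methoxy-5-methylphenyl)methyl]-2,4,6-trihydroxy-5-(3-methylbutyl)phenyl]-2-methylpropan-1-one (CNP0238575.0)
Conditions: BCl3 (8 equiv), CH2Cl2, −78 °C to rt; then MeOH, aq. HCl
Reagents that add atoms: none
Why: Chelation-controlled Lewis acid demethylation; boron bound to the acetyl oxygen delivers chloride to the methyl groups of the two flanking methoxy groups through six-membered chelates, whereas the third methoxy group of ring A, which sits between the methyl group and the CH2 bridge, has no neighbouring carbonyl and should stay, and the ring B phenols only form borates that hydrolyse on work-up.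

**Compound list**
1 | 2,4,6-trimethoxytoluene | Cc1c(OC)cc(OC)cc1OC | starting material
2 | 2,4,6-trimethoxy-3-methylbenzaldehyde | COc1cc(OC)c(C=O)c(OC)c1C | intermediate
3 | 5-methylhexane-2,4-dione | CC(C)C(=O)CC(C)=O | starting material
4 | (E)-6-methyl-1-(2,4,6-trimethoxy-3-methylphenyl)hept-1-ene-3,5-dione | COc1cc(OC)c(/C=C/C(=O)CC(=O)C(C)C)c(OC)c1C | intermediate
5 | 6-methyl-1-(2,4,6-trimethoxy-3-methylphenyl)heptane-3,5-dione | COc1cc(OC)c(CCC(=O)CC(=O)C(C)C)c(OC)c1C | intermediate
6 | (Z)-6-methyl-5-(trimethylsilyloxy)-1-(2,4,6-trimethoxy-3-methylphenyl)hept-4-en-3-one | COc1cc(OC)c(CCC(=O)/C=C(\O[Si](C)(C)C)C(C)C)c(OC)c1C | intermediate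
7 | (2Z,4Z)-6-methyl-3,5-bis(trimethylsilyloxy)-1-(2,4,6-trimethoxy-3-methylphenyl)hepta-2,4-diene | COc1cc(OC)c(C/C=C(\O[Si](C)(C)C)/C=C(\O[Si](C)(C)C)C(C)C)c(OC)c1C | intermediate
8 | diethyl 2-(3-methylbutyl)propanedioate | CCOC(=O)C(CCC(C)C)C(=O)OCC | starting material
9 | 2-(3-methylbutyl)propanedioic acid | CC(C)CCC(C(=O)O)C(=O)O | intermediate
10 | 2-(3-methylbutyl)propanedioyl dichloride | CC(C)CCC(C(=O)Cl)C(=O)Cl | intermediate
11 | (6Z)-8-methyl-2-(3-methylbutyl)-3,5-dioxo-7-(trimethylsilyloxy)-4-[(2,4,6-trimethoxy-3-methylphenyl)methyl]non-6-enoyl chloride, mixture of diastereomers, formed in the flask in step 8 | COc1cc(OC)c(CC(C(=O)C(CCC(C)C)C(=O)Cl)C(=O)/C=C(\O[Si](C)(C)C)C(C)C)c(OC)c1C | intermediate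
12 | 4-hydroxy-3-(3-methylbutyl)-6-(3-methyl-2-oxobutyl)-5-[(2,4,6-trimethoxy-3-methylphenyl)methyl]-2H-pyran-2-one, formed in the flask in step 8 | O=C1OC(CC(=O)C(C)C)=C(Cc2c(OC)cc(OC)c(C)c2OC)C(O)=C1CCC(C)C | intermediate
13 | methyl 8-methyl-2-(3-methylbutyl)-3,5,7-trioxo-4-[(2,4,6-trimethoxy-3-methylphenyl)methyl]nonanoate, mixture of diastereomers, formed in the flask in step 8 | COC(=O)C(CCC(C)C)C(=O)C(Cc1c(OC)cc(OC)c(C)c1OC)C(=O)CC(=O)C(C)C | intermediate
14 | 2-methyl-1-[2,4,6-trihydroxy-3-(3-methylbutyl)-5-[(2,4,6-trimethoxy-3-methylphenyl)methyl]phenyl]propan-1-one | COc1cc(OC)c(Cc2c(O)c(CCC(C)C)c(O)c(C(=O)C(C)C)c2O)c(OC)c1C | intermediate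
15 | 1-[3-[(3-acetyl-2,4,6-trimethoxy-5-methylphenyl)methyl]-2,4,6-trihydroxy-5-(3-methylbutyl)phenyl]-2-methylpropan-1-one | COc1c(C)c(OC)c(C(C)=O)c(OC)c1Cc1c(O)c(CCC(C)C)c(O)c(C(=O)C(C)C)c1O | intermediate
16 | 1-[3-[(3-acetyl-2,4-dihydroxy-6-methoxy-5-methylphenyl)methyl]-2,4,6-trihydroxy-5-(3-methylbutyl)phenyl]-2-methylpropan-1-one | COc1c(C)c(O)c(C(C)=O)c(O)c1Cc1c(O)c(CCC(C)C)c(O)c(C(=O)C(C)C)c1O | target

**Step count and risks**
Total steps: 10. Longest linear sequence: 8 steps (steps 1, 2, 3, 4, 5, 8, 9, 10); the malonyl branch (steps 6, 7) joins at step 8.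

Most likely to fail:

Step 8 (key step). The diacid chloride may oligomerise or lose HCl to a ketene faster than it is attacked by the hindered, substituted diene terminus. The moisture-sensitive diene may hydrolyse back to the diketone. The methanolysis and Claisen stage may stall on the hindered, fully substituted pyrone. The fallback uses known chemistry, sets out from aldehyde 2 and returns at 14, and joins the two rings by Friedel-Crafts benzylation instead of building ring B. Aldehyde 2 would be reduced with NaBH4 in MeOH to (2,4,6-trimethoxy-3-methylphenyl)methanol F1. Separately, commercial phloroglucinol would be C-acylated with isobutyryl chloride and AlCl3 in nitrobenzene/CH2Cl2 to 2-methyl-1-(2,4,6-trihydroxyphenyl)propan-1-one F2. This would be C-prenylated with one equivalent of prenyl bromide in aqueous KOH at 0 °C to 2-methyl-1-[2,4,6-trihydroxy-3-(3-methylbut-2-enyl)phenyl]propan-1-one F3, and hydrogenated over Pd/C to 2-methyl-1-[2,4,6-trihydroxy-3-(3-methylbutyl)phenyl]propan-1-one F4. Slow addition of F1 to an excess of F4 with catalytic p-TsOH in CH2Cl2/dioxane at rt should generate the benzylic cation stabilised by three methoxy groups, which alkylates the only free ring carbon of F4 and gives 14.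

Step 9. Acylation may go to the ring B oxygens instead of the ring A carbon. Ipso attack or protonation at B1 under the strong Lewis acid may split the CH2 bridge. Partial ether cleavage may begin early. The fallback sets out from 14 and returns at 15, and masks ring B before the acylation. Ac2O, pyridine and DMAP would convert 14 into 2-(3-methylbutyl)-4-(2-methylpropanoyl)-6-[(2,4,6-trimethoxy-3-methylphenyl)methyl]benzene-1,3,5-triyl triacetate F5, whose ring B is deactivated and carries no free OH. Friedel-Crafts acetylation with AcCl and SnCl4 in CH2Cl2 at 0 °C would then give 2-[(3-acetyl-2,4,6-trimethoxy-5-methylphenyl)methyl]-4-(3-methylbutyl)-6-(2-methylpropanoyl)benzene-1,3,5-triyl triacetate F6. Methanolysis with K2CO3 in MeOH at rt would remove the three aryl acetates and give 15.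

Step 10. The second ortho ether may resist cleavage once the first phenol is locked in a boron chelate. Forcing the reaction may also remove the twisted methyl ether that lies between the ring A methyl group and the CH2 bridge, or cleave the diarylmethane. The fallback sets out from 15 and returns at 16, and replaces discrimination among the ethers by discrimination among the phenols. Ac2O, pyridine and DMAP would convert 15 into the ring B triacetate 2-[(3-acetyl-2,4,6-trimethoxy-5-methylphenyl)methyl]-4-(3-methylbutyl)-6-(2-methylpropanoyl)benzene-1,3,5-triyl triacetate F6. BBr3 in CH2Cl2, −78 °C to 0 °C, would cleave all three ring A methyl ethers and give 2-[(3-acetyl-2,4,6-trihydroxy-5-methylphenyl)methyl]-4-(3-methylbutyl)-6-(2-methylpropanoyl)benzene-1,3,5-triyl triacetate F7. In F7 the ring A OH that lies between the methyl group and the CH2 bridge is the only phenol not hydrogen-bonded to the acetyl carbonyl and is the most acidic. One equivalent of TMSCHN2 in toluene/MeOH at 0 °C should therefore methylate it selectively to 2-[(3-acetyl-2,4-dihydroxy-6-methoxy-5-methylphenyl)methyl]-4-(3-methylbutyl)-6-(2-methylpropanoyl)benzene-1,3,5-triyl triacetate F8. K2CO3 in MeOH would then remove the acetates and give 16.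

**Further compounds**
F1 | step 8 | (2,4,6-trimethoxy-3-methylphenyl)methanol | COc1cc(OC)c(CO)c(OC)c1C
F2 | step 8 | 2-methyl-1-(2,4,6-trihydroxyphenyl)propan-1-one | CC(C)C(=O)c1c(O)cc(O)cc1O
F3 | step 8 | 2-methyl-1-[2,4,6-trihydroxy-3-(3-methylbut-2-enyl)phenyl]propan-1-one | CC(C)C(=O)c1c(O)cc(O)c(CC=C(C)C)c1O
F4 | step 8 | 2-methyl-1-[2,4,6-trihydroxy-3-(3-methylbutyl)phenyl]propan-1-one | CC(C)C(=O)c1c(O)cc(O)c(CCC(C)C)c1O
F5 | step 9 | 2-(3-methylbutyl)-4-(2-methylpropanoyl)-6-[(2,4,6-trimethoxy-3-methylphenyl)methyl]benzene-1,3,5-triyl triacetate | COc1cc(OC)c(Cc2c(OC(C)=O)c(CCC(C)C)c(OC(C)=O)c(C(=O)C(C)C)c2OC(C)=O)c(OC)c1C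
F6 | step 9 | 2-[(3-acetyl-2,4,6-trimethoxy-5-methylphenyl)methyl]-4-(3-methylbutyl)-6-(2-methylpropanoyl)benzene-1,3,5-triyl triacetate | COc1c(C)c(OC)c(C(C)=O)c(OC)c1Cc1c(OC(C)=O)c(CCC(C)C)c(OC(C)=O)c(C(=O)C(C)C)c1OC(C)=O
F7 | step 10 | 2-[(3-acetyl-2,4,6-trihydroxy-5-methylphenyl)methyl]-4-(3-methylbutyl)-6-(2-methylpropanoyl)benzene-1,3,5-triyl triacetate | Cc1c(O)c(C(C)=O)c(O)c(Cc2c(OC(C)=O)c(CCC(C)C)c(OC(C)=O)c(C(=O)C(C)C)c2OC(C)=O)c1O
F8 | step 10 | 2-[(3-acetyl-2,4-dihydroxy-6-methoxy-5-methylphenyl)methyl]-4-(3-methylbutyl)-6-(2-methylpropanoyl)benzene-1,3,5-triyl triacetate | COc1c(C)c(O)c(C(C)=O)c(O)c1Cc1c(OC(C)=O)c(CCC(C)C)c(OC(C)=O)c(C(=O)C(C)C)c1OC(C)=O
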